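(The numbers in the tables were computed for substances that don't exist; the scatter is artificial.)

**Amounts charged.** Alder and the south-east run look nearly alike: both hold 20 mM of electrophile, with 1.10 equiv of nucleophile in alder against 1.3 equiv in south-east.

| flask | electrophile | nucleophile | remark | time |
|---|---|---|---|---|
| south-east | 20 mM | 1.3 equiv | run made earlier |  |
| south | 20 mM | 3 equiv | run made earlier |  |
| alder | 20 mM | 1.10 equiv |  | 30 min |
| oak | 20 mM | 2.20 equiv |  | 30 min |

| run | time / min | electrophile / % | product / % |
|---|---|---|---|
| south-east | 1.33 | 88.3 | 11.3 |
| south-east | 2.00 | 83.3 | 17.2 |
| south-east | 3.00 | 78.3 | 22.4 |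
| south-east | 4.00 | 72.8 | 26.7 |
| south-east | 6.00 | 64.7 | 34.4 |
| south-east | 10.0 | 55.9 | 44.5 |
| south-east | 15.0 | 49.2 | 50.5 |
| south | 1.33 | 74.5 | 25.6 |
| south | 2.00 | 66.0 | 33.9 |
| south | 3.00 | 54.8 | 44.1 |
| south | 4.00 | 47.0 | 53.9 |
| south | 6.00 | 36.4 | 65.5 |
| south | 10.0 | 20.8 | 78.5 |
| south | 15.0 | 12.7 | 86.6 |

(scatter of a reading: 0.5 percentage points)

- part of the electrophile that has reacted at the end, alder
- part of the electrophile that has reacted at the end, oak
- what raising the equivalents of nucleophile from its lowest to its highest value here does to the part of the electrophile that has reacted (changes below 5 percentage points count as none) (no change / it rises / it falls)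

- acid set free is meant together with its idle adduct
- reactions considered so far: nucleophile + acid set free <-> idle adduct; nucleophile + acid set free <-> protonated nucleophile; electrophile + nucleophile -> acid set free + product

**Two per turnover.** Each turnover frees one acid, and a second nucleophile can take that acid up as protonated nucleophile, so a turnover may cost two nucleophiles. The rate of conversion is then the pace (rate constant times electrophile charged) times the share of electrophile left times the equivalents of free nucleophile. Integrated to the last readings, this gives a pace of 0.0759 min⁻¹ in south-east and 0.0766 min⁻¹ in south, close although their charges of nucleophile differ. Their mean is 0.0762 min⁻¹.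

**The reach.** The reach, the equivalents of nucleophile over two, is the conversion that the charge of nucleophile pays for at two per turnover. For alder it is 55.0%, lower than the 65.0% of south-east, whose product stands at 50.5% after 15.0 min. Alder's reach lies below full conversion, so its limiting reagent is the nucleophile, although it is charged in excess. Integrating over 30 min gives alder 51.6%, below its reach. Oak's reach of 110% lies above full conversion, and oak reckons to 86.5%. That is a rise of 35 percentage points against a margin of 5 points.

**The forecast.** The forecast, holding that “each electrophile consumes about two nucleophiles”, gave 52% for alder and 87% for oak, 0.50 points from this reckoning on oak, and said it rises.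

**The flasks.** Alder gives 52.0% and oak 87.1%; the answer to the trend is it rises, by 35 points.

    nucleophile + acid set free ⇌ idle adduct, settled at all times (K = 110 L mol⁻¹)
    nucleophile + acid set free ⇌ protonated nucleophile, settled at all times (K = 3.20 × 10⁵ L mol⁻¹)
    electrophile + nucleophile → acid set free + product (k = 4.00 L mol⁻¹ min⁻¹)

One minus conversion over reach puts alder's free nucleophile at 5.45% of its charge, and 5.6% stands there, less than the 48% of electrophile left. A neighbour of alder, charged with 4.40 equiv of nucleophile and otherwise as alder, has a reach of 220%, and the same pace reckons it to 99.8%. That flask gives 99.8%, with 0.17% of its electrophile left. Its free nucleophile reckons to 54.6% of charge and stands at 55%.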